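**Plan**

- The A ring of the target carries oxygen on alternate carbons (C5, C7, C8a), is fused to the pyranone through C4a–C8a and has its prenyl group on C8 next to C8a. This is the pattern of a folded polyketide chain, so the ring is cut at C4a–C5 back to a 2-aryl-4-pyranone with a β-keto ester side chain on C6.
- Further cuts: C5–C6 (carboxylation of a methyl ketone), C8–prenyl (enolate alkylation), C7–C8 (lateral acylation of a 6-methylpyranone), the pyranone ring (triketone from acetylacetone and a benzoate), and the B-ring prenyl group (allyl ether, Claisen rearrangement, cross-metathesis).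
- Forward order: the B ring is dressed first (steps 1–4), the pyranone C ring is made (steps 5–6), the side chain is grown on its methyl group (steps 7–9), the A ring is closed last (step 10), and the two MOM ethers are removed (step 11).
- Stereochemistry: the target has no stereocentre and no alkene with E/Z isomers, so there is no configuration to set. The single stereocentre of the side-chain intermediates is carried as the racemate and disappears when the A ring aromatises.

Key step: step 10

**Route**

Step 1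
Reactants: 1 methyl 3,4-dihydroxybenzoate; 2 allyl bromide (3-bromoprop-1-ene)
Product: 3 methyl 3-hydroxy-4-(prop-2-en-1-yloxy)benzoate
Conditions: K2CO3 (1.0 equiv), 2 (1.05 equiv), DMF, 0 °C → rt
Reagents that add atoms: none
Why: Williamson ether synthesis; the 4-OH, para to the ester, is the more acidic phenol, so with one equivalent of base its phenoxide should be alkylated preferentially.

Step 2
Reactants: 3 methyl 3-hydroxy-4-(prop-2-en-1-yloxy)benzoate
Product: 4 methyl 3,4-dihydroxy-5-(prop-2-en-1-yl)benzoate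
Conditions: N,N-diethylaniline, 195 °C, Ar
Reagents that add atoms: none
Why: Aromatic Claisen rearrangement; of the two ortho positions only C5 bears hydrogen and can re-aromatise, so the allyl group should arrive there alone.

Step 3
Reactants: 4 methyl 3,4-dihydroxy-5-(prop-2-en-1-yl)benzoate
Product: 5 methyl 3,4-bis(methoxymethoxy)-5-(prop-2-en-1-yl)benzoate
Conditions: MOMCl (3 equiv), i-Pr2NEt (4 equiv), CH2Cl2, 0 °C → rt
Reagents that add atoms: chloromethyl methyl ether, COCCl
Why: Standard O-alkylation of both phenols to base-stable MOM acetals, which tolerate every later carbanion step and leave under mild acid.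

Step 4
Reactants: 5 methyl 3,4-bis(methoxymethoxy)-5-(prop-2-en-1-yl)benzoate
Product: 6 methyl 3,4-bis(methoxymethoxy)-5-(3-methylbut-2-en-1-yl)benzoate
Conditions: Grubbs II (3 mol%), 2-methyl-2-butene (excess), CH2Cl2, 40 °C
Reagents that add atoms: 2-methyl-2-butene, CC=C(C)C
Why: Olefin cross-metathesis of a terminal allylarene with 2-methyl-2-butene is the usual way to turn an allyl into a prenyl group, and the loss of propene drives it.

Step 5
Reactants: 6 methyl 3,4-bis(methoxymethoxy)-5-(3-methylbut-2-en-1-yl)benzoate; 7 acetylacetone (pentane-2,4-dione)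
Product: 8 1-[3,4-bis(methoxymethoxy)-5-(3-methylbut-2-en-1-yl)phenyl]hexane-1,3,5-trione
Conditions: 7 (2.5 equiv), LDA (5 equiv), THF, −78 → 0 °C; then 6, 0 °C → rt; aq NH4Cl
Reagents that add atoms: none
Why: Claisen condensation of the acetylacetone dianion (Hauser–Harris acylation), which reacts at its more basic terminal carbon; the excess dianion takes up the acidic proton of the triketone.

Step 6
Reactants: 8 1-[3,4-bis(methoxymethoxy)-5-(3-methylbut-2-en-1-yl)phenyl]hexane-1,3,5-trione
Product: 9 2-[3,4-bis(methoxymethoxy)-5-(3-methylbut-2-en-1-yl)phenyl]-6-methyl-4H-pyran-4-one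
Conditions: PPh3 (2 equiv), CCl4 (5 equiv), Et3N (2.2 equiv), THF, 0 °C → rt
Reagents that add atoms: none
Why: Appel-type cyclodehydration of a 1,3,5-triketone, in which one terminal enol oxygen is activated and displaced 6-endo by the other, can give only this 4-pyranone, and the buffered, non-acidic medium should spare the MOM ethers and the prenyl alkene.

Step 7
Reactants: 9 2-[3,4-bis(methoxymethoxy)-5-(3-methylbut-2-en-1-yl)phenyl]-6-methyl-4H-pyran-4-one; 10 N-methoxy-N-methylacetamide
Product: 11 2-[3,4-bis(methoxymethoxy)-5-(3-methylbut-2-en-1-yl)phenyl]-6-(2-oxopropyl)-4H-pyran-4-one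
Conditions: LiHMDS (2.1 equiv), THF, −78 °C; then 10 (1.3 equiv), −78 → −20 °C; aq NH4Cl
Reagents that add atoms: none
Why: Lateral (vinylogous) deprotonation of the 6-methyl group gives an extended enolate that is acylated at the exocyclic carbon in a Weinreb ketone synthesis, the chelated tetrahedral adduct preventing a second addition.

Step 8
Reactants: 11 2-[3,4-bis(methoxymethoxy)-5-(3-methylbut-2-en-1-yl)phenyl]-6-(2-oxopropyl)-4H-pyran-4-one; 12 prenyl bromide (1-bromo-3-methylbut-2-ene)
Product: 13 rac-2-[3,4-bis(methoxymethoxy)-5-(3-methylbut-2-en-1-yl)phenyl]-6-(6-methyl-2-oxohept-5-en-3-yl)-4H-pyran-4-one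
Conditions: NaH (1.05 equiv), THF–DMF, 0 °C; then 12 (1.05 equiv), 0 °C → rt
Reagents that add atoms: none
Why: C-alkylation (SN2) of a stabilised enolate, since the methylene between the ketone and the pyranone is the only doubly activated site and a soft allylic bromide should favour carbon over oxygen; the new stereocentre is formed as the racemate.

Step 9
Reactants: 13 rac-2-[3,4-bis(methoxymethoxy)-5-(3-methylbut-2-en-1-yl)phenyl]-6-(6-methyl-2-oxohept-5-en-3-yl)-4H-pyran-4-one
Product: 15 methyl rac-4-{6-[3,4-bis(methoxymethoxy)-5-(3-methylbut-2-en-1-yl)phenyl]-4-oxo-4H-pyran-2-yl}-7-methyl-3-oxooct-6-enoate, via β-keto acid 14 (not isolated)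
Conditions: LDA (2.3 equiv), THF, −78 → −30 °C; CO2 (g), −78 °C; cold 1 M HCl to pH 3; then TMSCHN2, PhMe–MeOH, 0 °C
Reagents that add atoms: carbon dioxide, O=C=O; (trimethylsilyl)diazomethane, C[Si](C)(C)C=[N+]=[N-]
Why: Terminal carboxylation of a 1,3-dicarbonyl-type dianion (Harris polyanion chemistry), in which the last-formed methyl-derived carbanion is the most reactive site and the carboxylate formed cannot quench unreacted dianion, followed by diazoalkane esterification of the cold β-keto acid.

Step 10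
Reactants: 15 methyl rac-4-{6-[3,4-bis(methoxymethoxy)-5-(3-methylbut-2-en-1-yl)phenyl]-4-oxo-4H-pyran-2-yl}-7-methyl-3-oxooct-6-enoate
Product: 16 2-[3,4-bis(methoxymethoxy)-5-(3-methylbut-2-en-1-yl)phenyl]-5,7-dihydroxy-8-(3-methylbut-2-en-1-yl)-4H-chromen-4-one
Conditions: DBU (3 equiv), MeCN, 60 °C; then pH 5 phosphate buffer
Reagents that add atoms: none
Why: Proposed new method: DBU reversibly removes the side-chain proton that is alpha to the ketone and vinylogously alpha to the pyranone carbonyl, and the extended enolate (O–C4=C3–C2=C exocyclic) attacks the methyl ester through ring carbon C3 to form C4a–C5, after which loss of methoxide and two enolisations give the aromatic 5,7-dihydroxy ring, whose phenoxide makes the sequence irreversible. The closest known reaction type is the base-mediated Claisen (Dieckmann-type) cyclisation of 3,5,7-triketo esters to acylphloroglucinols, with the pyranone enol ether here standing in for one chain carbonyl, combined with the lateral-anion chemistry of 2-alkyl-4-pyranones. The A ring closes in a 6-(enolexo)-exo-trig mode. No stereocentre is created, and the one at the prenyl-bearing carbon is erased on aromatisation. The step needs acylation at C3 and not at the exocyclic carbon or at oxygen, and the tether secures this because only C3 attack gives a six-membered ring (the exocyclic carbon or the ketone oxygen would give a four-membered ring, the C4 oxygen an eight-membered one, and an aldol onto C4 would need a bridgehead alkene); the β-keto ester enolate that forms alongside is unproductive and equilibrates, and an amidine base free of alkoxide should avoid retro-Claisen cleavage and opening of the pyranone. Because the prenyl group already sits on the carbon that becomes C8, no 6-prenyl isomer can arise.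

Step 11
Reactants: 16 2-[3,4-bis(methoxymethoxy)-5-(3-methylbut-2-en-1-yl)phenyl]-5,7-dihydroxy-8-(3-methylbut-2-en-1-yl)-4H-chromen-4-one
Product: 17 epimedokoreanin B, 2-[3,4-dihydroxy-5-(3-methylbut-2-en-1-yl)phenyl]-5,7-dihydroxy-8-(3-methylbut-2-en-1-yl)-4H-chromen-4-one
Conditions: 3 M aq HCl, MeOH, 40 °C
Reagents that add atoms: none
Why: Acid-catalysed acetal methanolysis of the two aryl MOM ethers; dilute acid at modest temperature is the usual choice for prenylated flavonoids because it should not cyclise the prenyl groups onto the neighbouring phenols.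

**Compound list**

1 | methyl 3,4-dihydroxybenzoate | COC(=O)c1ccc(O)c(O)c1 | starting material
2 | allyl bromide | C=CCBr | starting material
3 | methyl 3-hydroxy-4-(prop-2-en-1-yloxy)benzoate | COC(=O)c1ccc(OCC=C)c(O)c1 | intermediate
4 | methyl 3,4-dihydroxy-5-(prop-2-en-1-yl)benzoate | COC(=O)c1cc(O)c(O)c(CC=C)c1 | intermediate
5 | methyl 3,4-bis(methoxymethoxy)-5-(prop-2-en-1-yl)benzoate | COC(=O)c1cc(OCOC)c(OCOC)c(CC=C)c1 | intermediate
6 | methyl 3,4-bis(methoxymethoxy)-5-(3-methylbut-2-en-1-yl)benzoate | COC(=O)c1cc(OCOC)c(OCOC)c(CC=C(C)C)c1 | intermediate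
7 | acetylacetone | CC(=O)CC(C)=O | starting material
8 | 1-[3,4-bis(methoxymethoxy)-5-(3-methylbut-2-en-1-yl)phenyl]hexane-1,3,5-trione | CC(=O)CC(=O)CC(=O)c1cc(OCOC)c(OCOC)c(CC=C(C)C)c1 | intermediate
9 | 2-[3,4-bis(methoxymethoxy)-5-(3-methylbut-2-en-1-yl)phenyl]-6-methyl-4H-pyran-4-one | Cc1cc(=O)cc(-c2cc(OCOC)c(OCOC)c(CC=C(C)C)c2)o1 | intermediate
10 | N-methoxy-N-methylacetamide | CC(=O)N(C)OC | starting material
11 | 2-[3,4-bis(methoxymethoxy)-5-(3-methylbut-2-en-1-yl)phenyl]-6-(2-oxopropyl)-4H-pyran-4-one | CC(=O)Cc1cc(=O)cc(-c2cc(OCOC)c(OCOC)c(CC=C(C)C)c2)o1 | intermediate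
12 | prenyl bromide | CC(C)=CCBr | starting material
13 | rac-2-[3,4-bis(methoxymethoxy)-5-(3-methylbut-2-en-1-yl)phenyl]-6-(6-methyl-2-oxohept-5-en-3-yl)-4H-pyran-4-one (racemate) | CC(=O)C(CC=C(C)C)c1cc(=O)cc(-c2cc(OCOC)c(OCOC)c(CC=C(C)C)c2)o1 | intermediate
14 | rac-4-{6-[3,4-bis(methoxymethoxy)-5-(3-methylbut-2-en-1-yl)phenyl]-4-oxo-4H-pyran-2-yl}-7-methyl-3-oxooct-6-enoic acid (racemate, not isolated) | OC(=O)CC(=O)C(CC=C(C)C)c1cc(=O)cc(-c2cc(OCOC)c(OCOC)c(CC=C(C)C)c2)o1 | intermediate
15 | methyl rac-4-{6-[3,4-bis(methoxymethoxy)-5-(3-methylbut-2-en-1-yl)phenyl]-4-oxo-4H-pyran-2-yl}-7-methyl-3-oxooct-6-enoate (racemate) | COC(=O)CC(=O)C(CC=C(C)C)c1cc(=O)cc(-c2cc(OCOC)c(OCOC)c(CC=C(C)C)c2)o1 | intermediate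
16 | 2-[3,4-bis(methoxymethoxy)-5-(3-methylbut-2-en-1-yl)phenyl]-5,7-dihydroxy-8-(3-methylbut-2-en-1-yl)-4H-chromen-4-one | Oc1cc(O)c2c(=O)cc(-c3cc(OCOC)c(OCOC)c(CC=C(C)C)c3)oc2c1CC=C(C)C | intermediate
17 | epimedokoreanin B (achiral) | CC(C)=CCc1cc(-c2cc(=O)c3c(O)cc(O)c(CC=C(C)C)c3o2)cc(O)c1O | target

**Count**

Total steps: 11. Longest linear sequence: 11 steps (1 → 17).

**Steps most likely to fail**

1. Step 10 (Proposed new method). The enolate may fail to acylate through the ring carbon, so that retro-Claisen fragmentation of the β-keto ester or slow intermolecular condensation takes over. The fallback uses known flavone chemistry, sets out from 6 and returns at 17. Commercial 2',4',6'-trihydroxyacetophenone is protected at its non-chelated 4-OH (MOMCl, 1 equiv, i-Pr2NEt) to give 1-[2,6-dihydroxy-4-(methoxymethoxy)phenyl]ethan-1-one F1. Its lithium polyanion (LiHMDS, 5 equiv, THF) is acylated by ester 6 in a crossed Claisen condensation to give 1-[3,4-bis(methoxymethoxy)-5-(3-methylbut-2-en-1-yl)phenyl]-3-[2,6-dihydroxy-4-(methoxymethoxy)phenyl]propane-1,3-dione F2. Buffered cyclodehydration (NaOAc, AcOH, 90 °C) should give 2-[3,4-bis(methoxymethoxy)-5-(3-methylbut-2-en-1-yl)phenyl]-5-hydroxy-7-(methoxymethoxy)-4H-chromen-4-one F3. O-Prenylation of the chelated 5-OH with 12 (K2CO3, acetone, reflux) gives 2-[3,4-bis(methoxymethoxy)-5-(3-methylbut-2-en-1-yl)phenyl]-7-(methoxymethoxy)-5-[(3-methylbut-2-en-1-yl)oxy]-4H-chromen-4-one F4. A Eu(fod)3-catalysed para-Claisen–Cope rearrangement (PhCl, NaHCO3, 85 °C) should move the prenyl group from O5 by way of C6 to C8 and give 2-[3,4-bis(methoxymethoxy)-5-(3-methylbut-2-en-1-yl)phenyl]-5-hydroxy-7-(methoxymethoxy)-8-(3-methylbut-2-en-1-yl)-4H-chromen-4-one F5. Acid methanolysis of its three MOM ethers under the conditions of step 11 gives 17.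

2. Step 9. The second deprotonation may be incomplete, and the β-keto acid may lose carbon dioxide before it is esterified, which would return 13. The fallback sets out from 9 and returns at 15, bypassing steps 7–9. Lateral lithiation of 9 (LiHMDS, THF, −78 °C) and alkylation with 12 give 2-[3,4-bis(methoxymethoxy)-5-(3-methylbut-2-en-1-yl)phenyl]-6-(4-methylpent-3-en-1-yl)-4H-pyran-4-one F6. A second lateral lithiation (LDA, −78 °C) and quenching with CO2 give rac-2-{6-[3,4-bis(methoxymethoxy)-5-(3-methylbut-2-en-1-yl)phenyl]-4-oxo-4H-pyran-2-yl}-5-methylhex-4-enoic acid F7. Activation with carbonyldiimidazole in THF gives the acyl imidazole rac-2-{6-[3,4-bis(methoxymethoxy)-5-(3-methylbut-2-en-1-yl)phenyl]-4-oxo-4H-pyran-2-yl}-1-(1H-imidazol-1-yl)-5-methylhex-4-en-1-one F8, which is not isolated. Masamune–Brooks chain extension with potassium methyl malonate, MgCl2 and Et3N then gives 15 after decarboxylation, under nearly neutral conditions.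

3. Step 6. The MOM ethers may be lost to the hydrogen chloride released, or the reaction may halt at an open-chain chloro enone. The fallback sets out from 6 and returns at 9, replacing steps 5–6. The kinetic lithium enolate of commercial (E)-4-methoxypent-3-en-2-one (LDA, THF, −78 °C, 2.2 equiv) is condensed with ester 6 in a Claisen reaction to give (E)-1-[3,4-bis(methoxymethoxy)-5-(3-methylbut-2-en-1-yl)phenyl]-5-methoxyhex-4-ene-1,3-dione F9. Warming with PPTS in toluene lets the enol oxygen add 6-endo to the β-methoxy enone and expel methanol, so the pyranone 9 forms by addition–elimination without any dehydrating agent.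

**Further compounds**

F1 | step 10 | 1-[2,6-dihydroxy-4-(methoxymethoxy)phenyl]ethan-1-one | CC(=O)c1c(O)cc(OCOC)cc1O
F2 | step 10 | 1-[3,4-bis(methoxymethoxy)-5-(3-methylbut-2-en-1-yl)phenyl]-3-[2,6-dihydroxy-4-(methoxymethoxy)phenyl]propane-1,3-dione | COCOc1cc(O)c(C(=O)CC(=O)c2cc(OCOC)c(OCOC)c(CC=C(C)C)c2)c(O)c1
F3 | step 10 | 2-[3,4-bis(methoxymethoxy)-5-(3-methylbut-2-en-1-yl)phenyl]-5-hydroxy-7-(methoxymethoxy)-4H-chromen-4-one | COCOc1cc(O)c2c(=O)cc(-c3cc(OCOC)c(OCOC)c(CC=C(C)C)c3)oc2c1
F4 | step 10 | 2-[3,4-bis(methoxymethoxy)-5-(3-methylbut-2-en-1-yl)phenyl]-7-(methoxymethoxy)-5-[(3-methylbut-2-en-1-yl)oxy]-4H-chromen-4-one | COCOc1cc(OCC=C(C)C)c2c(=O)cc(-c3cc(OCOC)c(OCOC)c(CC=C(C)C)c3)oc2c1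
F5 | step 10 | 2-[3,4-bis(methoxymethoxy)-5-(3-methylbut-2-en-1-yl)phenyl]-5-hydroxy-7-(methoxymethoxy)-8-(3-methylbut-2-en-1-yl)-4H-chromen-4-one | COCOc1cc(O)c2c(=O)cc(-c3cc(OCOC)c(OCOC)c(CC=C(C)C)c3)oc2c1CC=C(C)C
F6 | step 9 | 2-[3,4-bis(methoxymethoxy)-5-(3-methylbut-2-en-1-yl)phenyl]-6-(4-methylpent-3-en-1-yl)-4H-pyran-4-one | CC(C)=CCCc1cc(=O)cc(-c2cc(OCOC)c(OCOC)c(CC=C(C)C)c2)o1
F7 | step 9 | rac-2-{6-[3,4-bis(methoxymethoxy)-5-(3-methylbut-2-en-1-yl)phenyl]-4-oxo-4H-pyran-2-yl}-5-methylhex-4-enoic acid (racemate) | OC(=O)C(CC=C(C)C)c1cc(=O)cc(-c2cc(OCOC)c(OCOC)c(CC=C(C)C)c2)o1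
F8 | step 9 | rac-2-{6-[3,4-bis(methoxymethoxy)-5-(3-methylbut-2-en-1-yl)phenyl]-4-oxo-4H-pyran-2-yl}-1-(1H-imidazol-1-yl)-5-methylhex-4-en-1-one (racemate, not isolated) | O=C(C(CC=C(C)C)c1cc(=O)cc(-c2cc(OCOC)c(OCOC)c(CC=C(C)C)c2)o1)n1ccnc1
F9 | step 6 | (E)-1-[3,4-bis(methoxymethoxy)-5-(3-methylbut-2-en-1-yl)phenyl]-5-methoxyhex-4-ene-1,3-dione | CO/C(C)=C/C(=O)CC(=O)c1cc(OCOC)c(OCOC)c(CC=C(C)C)c1
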